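**Retrosynthetic overview**
1. Target ⇒ O-benzyl 3-methylidene oxolane: one H2/Pd operation adds H2 to the exocyclic alkene from the face opposite both aryl groups (sets C3) and frees the phenol.
2. 3-Methylidene oxolane ⇒ (Z)-vinylsilane ⇒ open-chain 1,6-enyne (a bis-benzylic allyl propargyl ether): a rhodium/H2 reductive bicyclization closes the oxolane and a rhodacyclopentene in the same event (sets C4), and H2 then opens the metallacycle to C4–CH3 and the vinylsilane.
3. Enyne ⇒ (S)-aryl propargylic alcohol + achiral cinnamyl tert-butyl carbonate: iridium-catalysed asymmetric allylic etherification makes the C5–O bond and sets C5.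
4. Building blocks ⇒ 3-hydroxy-4,5-dimethoxybenzaldehyde (benzylation, then asymmetric alkynylation sets C2) and methyl 3,4,5-trimethoxycinnamate (reduction, Boc carbonate).
5. Ring order: both benzene rings are bought; the oxolane is the only ring built, and it forms together with the temporary rhodacycle in step 6.

Assumption: compounds 1 and 5 are taken as catalogue materials, and the ligand antipodes named in steps 2 and 5 are those expected to give the stated configurations, to be confirmed on the first run (Mosher ester of 4, HPLC of 10).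

**Route**

Step 1
Reactants: 1 3-hydroxy-4,5-dimethoxybenzaldehyde
Product: 2 3-(benzyloxy)-4,5-dimethoxybenzaldehyde
Conditions: BnBr (1.1 equiv), K2CO3 (1.5 equiv), DMF, rt
Reagents that add atoms: benzyl bromide, BrCc1ccccc1
Why: Williamson ether synthesis on the phenoxide gives a benzyl ether that survives the organozinc, alkoxide, rhodium/H2 and basic steps and is removed by the final hydrogenation.

Step 2
Reactants: 2 3-(benzyloxy)-4,5-dimethoxybenzaldehyde; 3 ethynyltrimethylsilane
Product: 4 (1S)-1-[3-(benzyloxy)-4,5-dimethoxyphenyl]-3-(trimethylsilyl)prop-2-yn-1-ol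
Conditions: Me2Zn (3 equiv), 3 (3 equiv), (R,R)-ProPhenol (10 mol%), Ph3PO (20 mol%), toluene, 0 °C, 24 h
Reagents that add atoms: none
Why: Catalytic asymmetric alkynylation of an aldehyde (Trost dinuclear zinc–ProPhenol type) delivers the alkynylzinc to one aldehyde face inside the chiral dizinc pocket and so sets the carbinol centre (the future C2) as S.

Step 3
Reactants: 5 methyl (2E)-3-(3,4,5-trimethoxyphenyl)prop-2-enoate
Product: 6 (2E)-3-(3,4,5-trimethoxyphenyl)prop-2-en-1-ol
Conditions: i-Bu2AlH (2.2 equiv), CH2Cl2, −78 to 0 °C; Rochelle salt work-up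
Reagents that add atoms: none
Why: 1,2-Reduction of the enoate by the aluminium hydride gives the allylic alcohol without touching the E alkene.

Step 4
Reactants: 6 (2E)-3-(3,4,5-trimethoxyphenyl)prop-2-en-1-ol
Product: 7 tert-butyl (2E)-3-(3,4,5-trimethoxyphenyl)prop-2-en-1-yl carbonate
Conditions: Boc2O (1.2 equiv), DMAP (5 mol%), CH2Cl2, 0 °C to rt
Reagents that add atoms: di-tert-butyl dicarbonate, CC(C)(C)OC(=O)OC(=O)OC(C)(C)C
Why: DMAP-catalysed O-acylation gives the allylic carbonate whose leaving group ends as hindered tert-butoxide and CO2, so it does not compete as a nucleophile in step 5.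

Step 5
Reactants: 4 (1S)-1-[3-(benzyloxy)-4,5-dimethoxyphenyl]-3-(trimethylsilyl)prop-2-yn-1-ol; 7 tert-butyl (2E)-3-(3,4,5-trimethoxyphenyl)prop-2-en-1-yl carbonate
Product: 10 1-(benzyloxy)-2,3-dimethoxy-5-[(1S)-1-{[(1S)-1-(3,4,5-trimethoxyphenyl)prop-2-en-1-yl]oxy}-3-(trimethylsilyl)prop-2-yn-1-yl]benzene, via lithium alkoxide 8 (not isolated), via cuprous alkoxide 9 (not isolated)
Conditions: n-BuLi (1.0 equiv), THF, −78 to 0 °C; CuI (1.0 equiv), rt; then 7 (1.3 equiv), [Ir(cod)Cl]2 (2 mol%), (Sa,S,S)-BINOL bis(1-phenylethyl)phosphoramidite (4 mol%), THF, rt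
Reagents that add atoms: none
Why: Iridium-catalysed asymmetric allylic etherification with a copper alkoxide (Hartwig type) puts the alkoxide on the aryl-bearing terminus of the allyliridium intermediate under catalyst control, setting the new C–O centre (the future C5) as S while the propargylic centre is untouched.

Step 6
Reactants: 10 1-(benzyloxy)-2,3-dimethoxy-5-[(1S)-1-{[(1S)-1-(3,4,5-trimethoxyphenyl)prop-2-en-1-yl]oxy}-3-(trimethylsilyl)prop-2-yn-1-yl]benzene
Product: 12 (2S,3Z,4S,5S)-2-[3-(benzyloxy)-4,5-dimethoxyphenyl]-4-methyl-5-(3,4,5-trimethoxyphenyl)-3-[(trimethylsilyl)methylidene]oxolane, via rhodabicycle 11 (not isolated)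
Conditions: Rh(cod)2OTf (5 mol%), 2,2'-bis(diphenylphosphino)biphenyl (BIPHEP, 5 mol%), H2 (1 atm), ClCH2CH2Cl, 25 °C
Reagents that add atoms: none
Why: Hydrogen-mediated rhodium-catalysed reductive cyclization of a 1,6-enyne (Krische type) proceeds by oxidative cyclization on monovalent rhodium, which closes the oxolane and the rhodacyclopentene together with the CH2–Rh arm on the face opposite both aryl groups (sets C4 as S), and H2 then cleaves both Rh–C bonds with retention to leave the C4 methyl and the Z vinylsilane.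

Step 7
Reactants: 12 (2S,3Z,4S,5S)-2-[3-(benzyloxy)-4,5-dimethoxyphenyl]-4-methyl-5-(3,4,5-trimethoxyphenyl)-3-[(trimethylsilyl)methylidene]oxolane
Product: 13 (2R,4S,5S)-2-[3-(benzyloxy)-4,5-dimethoxyphenyl]-4-methyl-3-methylidene-5-(3,4,5-trimethoxyphenyl)oxolane
Conditions: KOSiMe3 (20 mol%), DMSO/H2O (20:1), 60 °C
Reagents that add atoms: none
Why: Base-catalysed protodesilylation through a pentacoordinate silicate replaces the vinylic C–Si bond by C–H without acid, so no stereocentre or benzylic ether is disturbed (the C2 descriptor changes from S to R only because the CIP priorities change).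

Step 8
Reactants: 13 (2R,4S,5S)-2-[3-(benzyloxy)-4,5-dimethoxyphenyl]-4-methyl-3-methylidene-5-(3,4,5-trimethoxyphenyl)oxolane
Product: 15 5-[(2R,3S,4S,5S)-3,4-dimethyl-5-(3,4,5-trimethoxyphenyl)oxolan-2-yl]-2,3-dimethoxyphenol, via benzyl ether 14 (not isolated)
Conditions: H2 (1 atm), 10% Pd/C, EtOAc, rt
Reagents that add atoms: none
Why: Heterogeneous syn-hydrogenation from the face opposite the two cis aryl groups puts the new C3–H on the C4-methyl face and the C3 methyl cis to the C2 aryl (C3 S), and hydrogenolysis of the aryl benzyl ether in the same flask frees the phenol.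

**Compound list**
1 | 3-hydroxy-4,5-dimethoxybenzaldehyde | COc1cc(C=O)cc(O)c1OC | starting material
2 | 3-(benzyloxy)-4,5-dimethoxybenzaldehyde | COc1cc(C=O)cc(OCc2ccccc2)c1OC | intermediate
3 | ethynyltrimethylsilane | C#C[Si](C)(C)C | starting material
4 | (1S)-1-[3-(benzyloxy)-4,5-dimethoxyphenyl]-3-(trimethylsilyl)prop-2-yn-1-ol | COc1cc([C@@H](C#C[Si](C)(C)C)O)cc(OCc2ccccc2)c1OC | intermediate
5 | methyl (2E)-3-(3,4,5-trimethoxyphenyl)prop-2-enoate | COC(=O)/C=C/c1cc(OC)c(OC)c(OC)c1 | starting material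
6 | (2E)-3-(3,4,5-trimethoxyphenyl)prop-2-en-1-ol | OC/C=C/c1cc(OC)c(OC)c(OC)c1 | intermediate
7 | tert-butyl (2E)-3-(3,4,5-trimethoxyphenyl)prop-2-en-1-yl carbonate | CC(C)(C)OC(=O)OC/C=C/c1cc(OC)c(OC)c(OC)c1 | intermediate
8 | lithium (1S)-1-[3-(benzyloxy)-4,5-dimethoxyphenyl]-3-(trimethylsilyl)prop-2-yn-1-olate | COc1cc([C@@H](C#C[Si](C)(C)C)[O-])cc(OCc2ccccc2)c1OC.[Li+] | intermediate (not isolated)
9 | cuprous (1S)-1-[3-(benzyloxy)-4,5-dimethoxyphenyl]-3-(trimethylsilyl)prop-2-yn-1-olate | COc1cc([C@@H](C#C[Si](C)(C)C)O[Cu])cc(OCc2ccccc2)c1OC | intermediate (not isolated)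
10 | 1-(benzyloxy)-2,3-dimethoxy-5-[(1S)-1-{[(1S)-1-(3,4,5-trimethoxyphenyl)prop-2-en-1-yl]oxy}-3-(trimethylsilyl)prop-2-yn-1-yl]benzene | COc1cc([C@@H](C#C[Si](C)(C)C)O[C@H](c3cc(OC)c(OC)c(OC)c3)C=C)cc(OCc2ccccc2)c1OC | intermediate
11 | rhodabicycle: cationic trivalent-rhodium 3-oxa-7-rhodabicyclo[3.3.0]oct-5-ene with BIPHEP on Rh, 3,4,5-trimethoxyphenyl on C2, 3-(benzyloxy)-4,5-dimethoxyphenyl on C4, SiMe3 on C6, the C8 methylene arm on the face opposite both aryl groups, triflate counter-ion | COc1cc([C@@H]2O[C@H](c3cc(OC)c(OC)c(OC)c3)[C@H]4C[Rh-]5([P+](c6ccccc6)(c6ccccc6)c6ccccc6-c6ccccc6[P+]5(c6ccccc6)c6ccccc6)C(=C24)[Si](C)(C)C)cc(OCc6ccccc6)c1OC.[O-]S(=O)(=O)C(F)(F)F | intermediate (not isolated)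
12 | (2S,3Z,4S,5S)-2-[3-(benzyloxy)-4,5-dimethoxyphenyl]-4-methyl-5-(3,4,5-trimethoxyphenyl)-3-[(trimethylsilyl)methylidene]oxolane | COc1cc([C@@H]2O[C@H](c3cc(OC)c(OC)c(OC)c3)[C@@H](C)/C2=C/[Si](C)(C)C)cc(OCc4ccccc4)c1OC | intermediate
13 | (2R,4S,5S)-2-[3-(benzyloxy)-4,5-dimethoxyphenyl]-4-methyl-3-methylidene-5-(3,4,5-trimethoxyphenyl)oxolane | COc1cc([C@@H]2O[C@H](c3cc(OC)c(OC)c(OC)c3)[C@@H](C)C2=C)cc(OCc4ccccc4)c1OC | intermediate
14 | (2R,3S,4S,5S)-2-[3-(benzyloxy)-4,5-dimethoxyphenyl]-3,4-dimethyl-5-(3,4,5-trimethoxyphenyl)oxolane | COc1cc([C@@H]2O[C@H](c3cc(OC)c(OC)c(OC)c3)[C@@H](C)[C@@H]2C)cc(OCc4ccccc4)c1OC | intermediate (not isolated)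
15 | 5-[(2R,3S,4S,5S)-3,4-dimethyl-5-(3,4,5-trimethoxyphenyl)oxolan-2-yl]-2,3-dimethoxyphenol | COc1cc([C@@H]2O[C@H](c3cc(OC)c(OC)c(OC)c3)[C@@H](C)[C@@H]2C)cc(O)c1OC | target

**Step count**
Total steps: 8. Longest linear sequence: 6 (steps 1, 2, 5, 6, 7, 8; the cinnamyl branch 3, 4, 5, 6, 7, 8 is equally long).

**Steps most likely to fail, with fallbacks**

The riskiest is step 6. A silyl-capped alkyne and an ether tether branched at both carbinol carbons are not standard substrates for this rhodium/H2 cyclization. If oxidative cyclization is slow, plain hydrogenation of the vinyl group or cycloisomerization to a diene can take over, and the 4,5-trans preference rests on analogy. The fallback sets out from 10 and replaces the metallacycle by palladium hydride chemistry. K2CO3 in MeOH removes the alkynyl silane to give the terminal enyne F1. Pd2(dba)3·CHCl3, P(o-tol)3, AcOH and Et3SiH in toluene then effect hydropalladation of the alkyne, 5-exo carbopalladation of the vinyl group anti to the aryl groups, and silane reduction of the alkylpalladium. This gives the methylidene oxolane directly and comes back to the route at 13, so step 7 is no longer needed.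

Second is step 7. An unactivated, fully substituted vinyl–SiMe3 may resist the silanolate, and warm basic DMSO could move the exocyclic alkene into conjugation with the C2 aryl. The fallback sets out from 12 and swaps protonolysis for halogen exchange followed by reduction. N-Iodosuccinimide in MeCN/ClCH2CN at 0 °C gives the vinyl iodide F2 with retention. Pd(PPh3)4 with HCO2H/Et3N in DMF then removes the iodine, and the route is rejoined at 13.

Third is step 8. Facial selectivity at C3 is substrate-controlled (two aryl groups against one methyl). Pd/C may also isomerize the alkene into the ring before reducing it, or cleave the allylic/benzylic C2–O bond. The fallback sets out from 13 and builds the C3 methyl by hydroboration and deoxygenation instead of hydrogenation. Bulky 9-BBN adds from the open face to give the alkylborane F3, which NaOH/H2O2 oxidizes to the primary alcohol F4. MsCl/Et3N gives the mesylate F5, and LiBHEt3 in THF reduces it to the benzyl ether 14, here isolated. The route is rejoined at 14, which is debenzylated with H2 and Pd/C as in step 8.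

**Further compounds**
F1 | step 6 | 1-(benzyloxy)-2,3-dimethoxy-5-[(1R)-1-{[(1S)-1-(3,4,5-trimethoxyphenyl)prop-2-en-1-yl]oxy}prop-2-yn-1-yl]benzene (terminal enyne) | COc1cc([C@@H](C#C)O[C@H](c3cc(OC)c(OC)c(OC)c3)C=C)cc(OCc2ccccc2)c1OC
F2 | step 7 | (2S,3Z,4S,5S)-2-[3-(benzyloxy)-4,5-dimethoxyphenyl]-3-(iodomethylidene)-4-methyl-5-(3,4,5-trimethoxyphenyl)oxolane (vinyl iodide) | COc1cc([C@@H]2O[C@H](c3cc(OC)c(OC)c(OC)c3)[C@@H](C)/C2=C/I)cc(OCc4ccccc4)c1OC
F3 | step 8 | 9-{[(2R,3S,4S,5S)-2-[3-(benzyloxy)-4,5-dimethoxyphenyl]-4-methyl-5-(3,4,5-trimethoxyphenyl)oxolan-3-yl]methyl}-9-borabicyclo[3.3.1]nonane (alkylborane) | COc1cc([C@@H]2O[C@H](c3cc(OC)c(OC)c(OC)c3)[C@@H](C)[C@@H]2CB5C6CCCC5CCC6)cc(OCc4ccccc4)c1OC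
F4 | step 8 | [(2R,3R,4S,5S)-2-[3-(benzyloxy)-4,5-dimethoxyphenyl]-4-methyl-5-(3,4,5-trimethoxyphenyl)oxolan-3-yl]methanol (primary alcohol) | COc1cc([C@@H]2O[C@H](c3cc(OC)c(OC)c(OC)c3)[C@@H](C)[C@@H]2CO)cc(OCc4ccccc4)c1OC
F5 | step 8 | [(2R,3R,4S,5S)-2-[3-(benzyloxy)-4,5-dimethoxyphenyl]-4-methyl-5-(3,4,5-trimethoxyphenyl)oxolan-3-yl]methyl methanesulfonate (mesylate) | COc1cc([C@@H]2O[C@H](c3cc(OC)c(OC)c(OC)c3)[C@@H](C)[C@@H]2COS(C)(=O)=O)cc(OCc4ccccc4)c1OC
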